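**Assumption:** the target has no stereocentre (it is achiral), so no enantiocontrol is needed; the two transient intermediates 7 and 8 are racemic and lose their stereocentres on dehydration.

**Retrosynthetic overview**
- Target ⇐ selective cleavage of the 5-OMe (peri to C4=O) of the 5,6,7,8-tetramethoxyflavonol.
- Ring C (the only ring formed; rings A and B are bought as arenes) ⇐ cyclodehydration of the ketol ArA–CO–CH(OH)–CO–ArB.
- Key C2–C3 bond ⇐ carbene-catalysed cross-benzoin: the B-ring aldehyde as acyl anion (Breslow intermediate) attacks the aldehyde carbon of the A-ring arylglyoxal, so two natively electrophilic carbonyl carbons are joined.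
- Arylglyoxal ⇐ Riley oxidation of 2-hydroxy-3,4,5,6-tetramethoxyacetophenone ⇐ bromination / Cu methoxylation ⇐ ortho-acetylation of 3,4,5-trimethoxyphenol.

Note: acetophenone 2 is also sold by fine-chemical suppliers; buying it removes step 1.

**Step 1**
Reactants: 1 3,4,5-trimethoxyphenol
Product: 2 1-(6-hydroxy-2,3,4-trimethoxyphenyl)ethan-1-one
Conditions: AcOH, BF3·OEt2 (3 equiv), 90 °C; then H2O
Reagents that add atoms: acetic acid CC(=O)O
Why: BF3-mediated Friedel–Crafts (Fries-type) ortho-acylation; the two free ring positions are equivalent by symmetry and the BF2 chelate of the product blocks a second acylation.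

**Step 2**
Reactants: 2 1-(6-hydroxy-2,3,4-trimethoxyphenyl)ethan-1-one
Product: 3 1-(3-bromo-2-hydroxy-4,5,6-trimethoxyphenyl)ethan-1-one
Conditions: NBS (1.05 equiv), MeCN, 0 °C → rt
Reagents that add atoms: N-bromosuccinimide O=C1CCC(=O)N1Br
Why: electrophilic aromatic bromination at the single free ring position (ortho to OH), which is far faster on this electron-rich ring than α-bromination of the ketone.

**Step 3**
Reactants: 3 1-(3-bromo-2-hydroxy-4,5,6-trimethoxyphenyl)ethan-1-one
Product: 4 1-(2-hydroxy-3,4,5,6-tetramethoxyphenyl)ethan-1-one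
Conditions: NaOMe (8 equiv, 25% in MeOH), CuBr (20 mol %), DMF, 110 °C; then aq. HCl
Reagents that add atoms: sodium methoxide [Na+].[O-]C
Why: Ullmann-type Cu(I)-catalysed methoxylation of an aryl bromide ortho to a phenoxide, the same substitution pattern as the 5-bromovanillin → syringaldehyde conversion.

**Step 4**
Reactants: 4 1-(2-hydroxy-3,4,5,6-tetramethoxyphenyl)ethan-1-one
Product: 5 2-(2-hydroxy-3,4,5,6-tetramethoxyphenyl)-2-oxoacetaldehyde (drawn open-chain; equilibrates with its cyclic lactol; used dry)
Conditions: SeO2 (1.3 equiv), 1,4-dioxane/H2O (30:1), 100 °C; filter Se, azeotrope with PhMe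
Reagents that add atoms: selenium dioxide O=[Se]=O
Why: Riley oxidation of an aryl methyl ketone to the arylglyoxal; the ring is fully substituted and the OMe groups are inert, so the acetyl CH3 is the only oxidisable site.

**Step 5**
Reactants: 5 2-(2-hydroxy-3,4,5,6-tetramethoxyphenyl)-2-oxoacetaldehyde; 6 3-hydroxy-4,5-dimethoxybenzaldehyde (1.3 equiv)
Product: 9 3-hydroxy-2-(3-hydroxy-4,5-dimethoxyphenyl)-5,6,7,8-tetramethoxy-4H-chromen-4-one, via cross-benzoin ketol 7 (not isolated), via cyclic hemiketal 8 (not isolated)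
Conditions: 2-(pentafluorophenyl)-6,7-dihydro-5H-pyrrolo[2,1-c][1,2,4]triazol-2-ium BF4 (20 mol %), i-Pr2NEt (20 mol %), 4 Å MS, THF, 40 °C; then AcOH, TsOH·H2O (30 mol %), 80 °C
Reagents that add atoms: none
Why: Proposed new method: the triazolylidene adds to the unhindered aldehyde of 6 to give a Breslow intermediate (acyl anion equivalent) that attacks the strongly electrophilic α-keto aldehyde carbon of 5 (released from its lactol form), a cross-benzoin reaction whose closest known type is the NHC-catalysed chemoselective cross-benzoin of aldehydes with α-keto esters and other activated carbonyl acceptors; should 5 act as donor instead, the regioisomeric ketol equilibrates with 7 through the shared enediol, and the ortho phenol then closes hemiketal 8, which acid dehydrates to the aromatic pyranone 9 with water as the only by-product.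

**Step 6**
Reactants: 9 3-hydroxy-2-(3-hydroxy-4,5-dimethoxyphenyl)-5,6,7,8-tetramethoxy-4H-chromen-4-one
Product: 10 3-demethyldigicitrin, 3,5-dihydroxy-2-(3-hydroxy-4,5-dimethoxyphenyl)-6,7,8-trimethoxy-4H-chromen-4-one
Conditions: AlCl3 (6 equiv), MeCN, 0 °C → rt; then 2 M HCl, 50 °C
Reagents that add atoms: none
Why: chelation-controlled Lewis-acid ether cleavage; only the 5-OMe can form a six-membered Al chelate with the C4 carbonyl, so it is cleaved selectively while the other five OMe groups remain.

**Compound list**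
1 | 3,4,5-trimethoxyphenol | COc1cc(O)cc(OC)c1OC | starting material
2 | 1-(6-hydroxy-2,3,4-trimethoxyphenyl)ethan-1-one | CC(=O)c1c(O)cc(OC)c(OC)c1OC | intermediate
3 | 1-(3-bromo-2-hydroxy-4,5,6-trimethoxyphenyl)ethan-1-one | CC(=O)c1c(O)c(Br)c(OC)c(OC)c1OC | intermediate
4 | 1-(2-hydroxy-3,4,5,6-tetramethoxyphenyl)ethan-1-one | CC(=O)c1c(O)c(OC)c(OC)c(OC)c1OC | intermediate
5 | 2-(2-hydroxy-3,4,5,6-tetramethoxyphenyl)-2-oxoacetaldehyde (open-chain form) | O=CC(=O)c1c(O)c(OC)c(OC)c(OC)c1OC | intermediate
6 | 3-hydroxy-4,5-dimethoxybenzaldehyde | COc1cc(C=O)cc(O)c1OC | starting material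
7 | 2-hydroxy-1-(2-hydroxy-3,4,5,6-tetramethoxyphenyl)-3-(3-hydroxy-4,5-dimethoxyphenyl)propane-1,3-dione (racemic) | COc1cc(C(=O)C(O)C(=O)c2c(O)c(OC)c(OC)c(OC)c2OC)cc(O)c1OC | intermediate
8 | 2,3-dihydroxy-2-(3-hydroxy-4,5-dimethoxyphenyl)-5,6,7,8-tetramethoxychroman-4-one (racemic diastereomer mixture) | COc1cc(C2(O)Oc3c(OC)c(OC)c(OC)c(OC)c3C(=O)C2O)cc(O)c1OC | intermediate
9 | 3-hydroxy-2-(3-hydroxy-4,5-dimethoxyphenyl)-5,6,7,8-tetramethoxy-4H-chromen-4-one | COc1cc(-c2oc3c(OC)c(OC)c(OC)c(OC)c3c(=O)c2O)cc(O)c1OC | intermediate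
10 | 3-demethyldigicitrin, 3,5-dihydroxy-2-(3-hydroxy-4,5-dimethoxyphenyl)-6,7,8-trimethoxy-4H-chromen-4-one (achiral) | COc1cc(-c2oc3c(OC)c(OC)c(OC)c(O)c3c(=O)c2O)cc(O)c1OC | target

**Step count**
Total steps: 6. Longest linear sequence: 6 (1 → 2 → 3 → 4 → 5 → 9 → 10); aldehyde 6 is bought and enters at step 5.

**Three steps most likely to fail**

Step 5 (carbene cross-benzoin / cyclodehydration). The risks are internal redox of the glyoxal on the carbene (giving a mandelate-type lactone), homo-benzoin of 6, and retro-Claisen cleavage of ketol 7. Fallback: abandon the cross-benzoin and build ring C by chalcone oxidation, setting out from acetophenone 4 (with aldehyde 6) and coming back at flavonol 9. Claisen–Schmidt condensation (KOH, EtOH, rt) gives the chalcone (E)-1-(2-hydroxy-3,4,5,6-tetramethoxyphenyl)-3-(3-hydroxy-4,5-dimethoxyphenyl)prop-2-en-1-one F1. Algar–Flynn–Oyamada oxidation (30% H2O2, aq. NaOH, MeOH, 0 °C) then closes it to 9. The 6'-methoxy group favours some aurone, so the oxidation is kept cold and dilute.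

Step 4 (Riley oxidation). The risks are over-oxidation to the glyoxylic acid and loss of the polar glyoxal/lactol on isolation. Fallback: reach the same oxidation level by nitrosation instead of oxygen transfer, setting out from 4 and coming back at 5. Isoamyl nitrite with HCl in Et2O/THF at 0 °C → rt gives the α-oximino ketone (E)-2-(hydroxyimino)-1-(2-hydroxy-3,4,5,6-tetramethoxyphenyl)ethan-1-one F2. Trans-oximation with aqueous formaldehyde / conc. HCl at rt then releases glyoxal 5.

Step 3 (Cu methoxylation). The risks are hydrodebromination back to 2 and base-mediated self-condensation of the acetyl group at 110 °C. Fallback: bring in the extra oxygen by formylation and Dakin oxidation instead of through the halide, setting out from 2 and coming back at 4. Duff formylation (hexamethylenetetramine, TFA, 80 °C; then aq. HCl) at the free ring position gives 3-acetyl-2-hydroxy-4,5,6-trimethoxybenzaldehyde F3. Dakin oxidation (H2O2, aq. NaOH, 0 °C → rt; the aldehyde reacts faster than the ketone) gives 1-(2,3-dihydroxy-4,5,6-trimethoxyphenyl)ethan-1-one F4. Methylation of the dianion (NaH 2.2 equiv, DMSO, then MeI 1.0 equiv) alkylates the non-chelated 3-oxide and gives 4.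

**Further compounds**
F1 | step 5 | (E)-1-(2-hydroxy-3,4,5,6-tetramethoxyphenyl)-3-(3-hydroxy-4,5-dimethoxyphenyl)prop-2-en-1-one | COc1cc(/C=C/C(=O)c2c(O)c(OC)c(OC)c(OC)c2OC)cc(O)c1OC
F2 | step 4 | (E)-2-(hydroxyimino)-1-(2-hydroxy-3,4,5,6-tetramethoxyphenyl)ethan-1-one | O/N=C/C(=O)c1c(O)c(OC)c(OC)c(OC)c1OC
F3 | step 3 | 3-acetyl-2-hydroxy-4,5,6-trimethoxybenzaldehyde | CC(=O)c1c(O)c(C=O)c(OC)c(OC)c1OC
F4 | step 3 | 1-(2,3-dihydroxy-4,5,6-trimethoxyphenyl)ethan-1-one | CC(=O)c1c(O)c(O)c(OC)c(OC)c1OC
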